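**Retrosynthetic overview**

1. Structural feature: the target is two drim-8-ene halves joined through C11–C11' on a C2 axis. With each half numbered as a drimane, ring A is C1–C5/C10 (gem-dimethyl at C4) and ring B is C5–C10 (C8(Me)=C9, C5–H trans to C10–Me). Each ring A is a 2,2,6-trimethylcyclohexanone (C5 = carbonyl carbon, C10 = its only enolisable carbon), and C6–C9 of both rings B plus C11/C11' form one linear C12 chain.
2. The C8=C9 alkenes come from bis(drim-8-en-7-one) 13 by removal of the C7 oxygen; 13 comes from bis(trans-decal-7-one) 11 by dehydrogenation through the silyl enol ether 12; 11 comes from bis(Δ5-en-7-one) 10 by dissolving-metal reduction.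
3. Key disconnection of 10: C9–C10 and C5=C6 on both halves at once, leading to the chiral imine 7 of ketone 5 and the C12 bis-enone 4.
4. 4 comes from succinaldehyde 2 and two equivalents of ylide 3; 7 comes from 5 and (S)-1-phenylethylamine 6.
5. Ring order: both rings A are purchased; both rings B are closed in the same operation.

Key step: step 4

Assumption: the (S)-1-phenylethyl imine of 5 is taken to direct C–C bond formation to the same enamine face as the imines of simpler α-methylcyclanones, which corresponds to the 10β-methyl group of the target; if the gem-dimethyl group reversed this sense, the (R)-amine would be used.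

**Route**

Step 1
Reactants: 1 2,5-dimethoxytetrahydrofuran (cis/trans mixture)
Product: 2 succinaldehyde (butanedial)
Conditions: H2O, 90 °C, 2 h, MeOH distilled off; extraction into CH2Cl2, used at once
Reagents that add atoms: water, O
Why: Acetal hydrolysis of the cyclic bis-acetal in hot water should unmask both aldehyde groups, and the dialdehyde is used fresh because it oligomerises on standing.

Step 2
Reactants: 2 succinaldehyde; 3 3-(triphenylphosphoranylidene)butan-2-one (2.3 equiv)
Product: 4 (3E,7E)-3,8-dimethyldeca-3,7-diene-2,9-dione
Conditions: toluene, 80 °C, 16 h, slow addition of 2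
Reagents that add atoms: none
Why: Two-fold Wittig olefination with the stabilised α-methyl keto ylide should give the trisubstituted enone on each side, with E geometry following from reversible oxaphosphetane formation.

Step 3
Reactants: 5 2,2,6-trimethylcyclohexanone (racemic); 6 (S)-1-phenylethylamine (1.3 equiv)
Product: 7 (S)-N-(2,2,6-trimethylcyclohexylidene)-1-phenylethanamine (ring C6 epimers, tautomeric with the C1=C6 secondary enamine)
Conditions: TiCl4 (0.6 equiv), Et3N (3 equiv), toluene, 0 °C → 110 °C; filtration, distillation
Reagents that add atoms: none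
Why: Ketimine condensation driven by titanium tetrachloride as Lewis acid and water scavenger is the dependable way to an imine of a ketone flanked by a quaternary and a tertiary carbon, and the racemic ring centre is irrelevant because it becomes sp2 in the enamine tautomer.

Step 4
Reactants: 4 (3E,7E)-3,8-dimethyldeca-3,7-diene-2,9-dione; 7 (S)-1-phenylethyl imine of 2,2,6-trimethylcyclohexanone (2.6 equiv)
Product: 10 bis(Δ5-en-7-one) 11,11'-bi(drim-5-en-7-one), via bis-imine Michael adduct 8 (not isolated), via tetraketone 9 (not isolated)
Conditions: THF (2 M in 4), 1.2 GPa, 40 °C, 72 h; then 10% aq AcOH–THF, 40 °C; then, after extraction and solvent switch without purification, NaOMe (0.5 equiv), MeOH, 60 °C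
Reagents that add atoms: none
Why: Proposed new method: imine 7 equilibrates with its only possible secondary enamine (C5=C10), which should add through C10 to the β-carbon C9 of each s-cis enone arm of 4 in a compact aza-ene-like transition state with concerted N–H transfer to C8, pressure supplying the driving force that the β-alkylated, α-methylated acceptor otherwise lacks; the closest known reaction type is the chiral-imine Michael addition of α-methylcyclanone imines to β-unsubstituted vinyl ketones followed by Robinson cyclisation. Aqueous acetic acid then hydrolyses both imines to tetraketone 9, and methoxide closes each ring B by 6-(enolendo)-exo-trig aldol addition of the C6 methyl-ketone enolate onto the C5 carbonyl followed by E1cB dehydration to the C5=C6 enone, ring A having no enolisable position that could compete. The C10 stereocentre of each half is set by the (S)-1-phenylethyl group, whose phenyl ring shields one face of the planar enamine so that C9 bonds to the opposite face, and because the racemic ketone passes through this planar enamine the step is stereoconvergent. The C8 and C9 centres are not controlled and need not be, since both become sp2 in step 7. The step needs 1,4-addition on both arms without cross-reaction between them: the neutral concerted proton transfer avoids a free enolate that could attack the second enone arm, the α-methyl groups block amine-triggered cyclisation of 4, and the excess of 7 drives the second addition. Because the same auxiliary controls both additions, a facial error on one arm gives a diastereomer (removable at the stage of 13) and not the enantiomer.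

Step 5
Reactants: 10 11,11'-bi(drim-5-en-7-one)
Product: 11 11,11'-bi(5α-driman-7-one)
Conditions: Li (6 equiv), NH3(l)–THF, t-BuOH (2 equiv), −78 °C → −33 °C; solid NH4Cl
Reagents that add atoms: none
Why: Dissolving-metal reduction of each enone should protonate the C5 carbanion axially on the face opposite to the C10 methyl group, setting the trans ring fusion (C5–H α) on both halves before the enolate is protonated to the ketone on quench.

Step 6
Reactants: 11 11,11'-bi(5α-driman-7-one)
Product: 12 7,7'-bis(trimethylsilyloxy)-11,11'-bi(5α-drim-7-ene)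
Conditions: TMSCl (6 equiv), NaI (6 equiv), Et3N (8 equiv), MeCN, 20 °C → 50 °C
Reagents that add atoms: chlorotrimethylsilane, C[Si](C)(C)Cl
Why: Equilibrating silyl enol ether formation with iodotrimethylsilane made in situ should give the thermodynamic tetrasubstituted C7=C8 isomer, favoured both by the higher substitution at C8 and by the preference of trans-decal-2-one-type ketones to enolise away from the ring fusion.

Step 7
Reactants: 12 7,7'-bis(trimethylsilyloxy)-11,11'-bi(5α-drim-7-ene)
Product: 13 11,11'-bi(drim-8-en-7-one)
Conditions: Pd(OAc)2 (2.4 equiv), MeCN, 40 °C; chromatography, crystallisation of the C2-symmetric isomer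
Reagents that add atoms: none
Why: Saegusa oxidation through the divalent palladium enolate at C8 and β-hydride elimination of the C9 hydrogen should give the tetrasubstituted C8=C9 enone, which erases the uncontrolled C8 and C9 centres so that all diastereomers of 12 converge on one compound.

Step 8
Reactants: 13 11,11'-bi(drim-8-en-7-one)
Product: 14 11,11'-bi(drim-8-ene), the target
Conditions: AlCl3 (12 equiv), LiAlH4 (4 equiv), Et2O, 0 °C; then 13, 35 °C; aqueous work-up
Reagents that add atoms: none
Why: Mixed chloroalane reduction (hydride–Lewis acid deoxygenation of an enone) should reduce C7=O, ionise the aluminium alkoxide to the C7–C8–C9 allyl cation and deliver a second hydride to the unhindered secondary terminus C7, leaving the tetrasubstituted C8=C9 alkene in place and C5 and C10 untouched.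

**Compound list**

The C10 geometry is that of the target from compound 8 onward; the R/S label at C10 changes only because substituent priorities change.

1 | 2,5-dimethoxytetrahydrofuran | COC1CCC(OC)O1 | starting material
2 | succinaldehyde | O=CCCC=O | intermediate
3 | 3-(triphenylphosphoranylidene)butan-2-one | CC(=O)C(C)=P(c1ccccc1)(c1ccccc1)c1ccccc1 | starting material
4 | (3E,7E)-3,8-dimethyldeca-3,7-diene-2,9-dione | CC(=O)/C(C)=C/CC/C=C(\C)C(C)=O | intermediate
5 | 2,2,6-trimethylcyclohexanone (racemic) | CC1CCCC(C)(C)C1=O | starting material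
6 | (S)-1-phenylethylamine | C[C@H](N)c1ccccc1 | starting material
7 | (S)-N-(2,2,6-trimethylcyclohexylidene)-1-phenylethanamine (ring C6 epimers) | CC1CCCC(C)(C)C1=N[C@@H](C)c1ccccc1 | intermediate
8 | bis-imine Michael adduct: 3,8-dimethyldecane-2,9-dione carrying at C4 and C7 a (1R)-1,3,3-trimethyl-2-[(S)-1-phenylethylimino]cyclohexyl group (chain C3, C4, C7, C8 unassigned) | CC(=O)C(C)C(CCC(C(C)C(C)=O)[C@@]1(C)CCCC(C)(C)C1=N[C@@H](C)c1ccccc1)[C@@]1(C)CCCC(C)(C)C1=N[C@@H](C)c1ccccc1 | intermediate
9 | tetraketone: 3,8-dimethyl-4,7-bis[(1R)-1,3,3-trimethyl-2-oxocyclohexyl]decane-2,9-dione (chain centres unassigned) | CC(=O)C(C)C(CCC(C(C)C(C)=O)[C@@]1(C)CCCC(C)(C)C1=O)[C@@]1(C)CCCC(C)(C)C1=O | intermediate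
10 | (10R,10'R)-11,11'-bi(drim-5-en-7-one): C2-symmetric bis(Δ5-en-7-one), C8 and C9 epimer mixture | CC1C(CCC2C(C)C(=O)C=C3C(C)(C)CCC[C@]23C)[C@@]2(C)CCCC(C)(C)C2=CC1=O | intermediate
11 | (5S,10R,5'S,10'R)-11,11'-bi(5α-driman-7-one): trans-fused bis-ketone, C8 and C9 epimer mixture | CC1C(CCC2C(C)C(=O)C[C@H]3C(C)(C)CCC[C@]23C)[C@@]2(C)CCCC(C)(C)[C@@H]2CC1=O | intermediate
12 | (5S,10S,5'S,10'S)-7,7'-bis(trimethylsilyloxy)-11,11'-bi(5α-drim-7-ene), C9 epimer mixture | C[Si](C)(C)OC1=C(C)C(CCC2C(C)=C(O[Si](C)(C)C)C[C@H]3C(C)(C)CCC[C@]23C)[C@@]2(C)CCCC(C)(C)[C@@H]2C1 | intermediate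
13 | (5S,10S,5'S,10'S)-11,11'-bi(drim-8-en-7-one) | CC1=C(CCC2=C(C)C(=O)C[C@H]3C(C)(C)CCC[C@]23C)[C@@]2(C)CCCC(C)(C)[C@@H]2CC1=O | intermediate
14 | (5S,10S,5'S,10'S)-11,11'-bi(drim-8-ene) = 1,1'-(ethane-1,2-diyl)bis[(4aS,8aS)-2,5,5,8a-tetramethyl-3,4,4a,5,6,7,8,8a-octahydronaphthalene] | CC1=C(CCC2=C(C)CC[C@H]3C(C)(C)CCC[C@]23C)[C@@]2(C)CCCC(C)(C)[C@@H]2CC1 | target

**Totals**

Total step count: 8. Longest linear sequence: 7 steps (steps 1, 2, 4, 5, 6, 7, 8).

**Steps most likely to fail**

Step 4. The tetrasubstituted enamine carbon may fail to reach the β-carbon of an α,β-disubstituted enone even under pressure, or only one arm may react. Under base the congested C9–C10 bond may cleave by retro-Michael reaction, or a mono-adduct may cyclise onto its free enone arm. Fallback (known chemistry, one half at a time, C11–C11' bond made last), setting out from 7 and returning at 11: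
- 7 is combined with 3-methylbut-3-en-2-one, a β-unsubstituted vinyl ketone (THF, 40 °C), to give the monomeric imine adduct F1.
- Aqueous AcOH hydrolyses this to the diketone F2, and NaOMe in MeOH cyclises it to 11-nordrim-5-en-7-one F3.
- Li/NH3 with t-BuOH gives the trans-fused 11-nor-5α-driman-7-one F4.
- TMSCl/NaI/Et3N gives the silyl enol ether F5, and Pd(OAc)2 in MeCN gives 11-nordrim-8-en-7-one F6, whose β-carbon C9 carries only hydrogen.
- Mukaiyama–Michael addition of 1-methoxy-1-(trimethylsilyloxy)ethene (TiCl4, CH2Cl2, −78 °C, aqueous work-up) places C11 and a carboxyl carbon on C9 to give methyl 7-oxo-5α-drimane-11-carboxylate F7.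
- LiOH in aqueous THF gives the keto acid F8.
- Kolbe electrolysis of F8 (Pt electrodes, MeOH, NaOMe (0.1 equiv)) couples two C11 radicals, forms the C11–C11' bond and returns to the route at 11; steps 6 to 8 follow unchanged.

Step 8. The allyl cation may take hydride at C9 instead of C7, lose a proton to a diene, or be trapped by the alkene of the other half under the Lewis-acidic conditions. Fallback, setting out from 13 and returning at 14: ethane-1,2-dithiol with BF3·OEt2 (CH2Cl2, 0 °C) converts both C7 carbonyls into dithiolanes to give the bis(dithiolane) F9, with the C8=C9 bonds left in place. Reductive desulfurisation with Raney Ni (EtOH, reflux) then gives 14 without a cationic intermediate.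

Step 7 (with step 6). Enolisation may run toward C6 instead of C8, palladation of the tetrasubstituted enol ether next to the quaternary C10 may be slow, or β-hydride loss may occur from the C8 methyl group to give the exocyclic enone. Fallback, setting out from 11 and returning at 13: acid-mediated bromination through the more substituted enol (PhNMe3Br3, THF, 0 °C) gives 8,8'-dibromo-11,11'-bi(5α-driman-7-one) F10. Dehydrobromination (Li2CO3, LiBr, DMF, 120 °C) under equilibrating conditions then gives the endocyclic enone 13, bypassing both the silyl enol ether and the palladium step.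

**Further compounds**

F1 | step 4 | (S)-1-phenylethyl imine of (6R)-2,2,6-trimethyl-6-(2-methyl-3-oxobutyl)cyclohexanone (side-chain epimers) | CC(=O)C(C)C[C@@]1(C)CCCC(C)(C)C1=N[C@@H](C)c1ccccc1
F2 | step 4 | (6R)-2,2,6-trimethyl-6-(2-methyl-3-oxobutyl)cyclohexanone (side-chain epimers) | CC(=O)C(C)C[C@@]1(C)CCCC(C)(C)C1=O
F3 | step 4 | 11-nordrim-5-en-7-one, (4aR)-3,4a,8,8-tetramethyl-4,4a,5,6,7,8-hexahydronaphthalen-2(3H)-one (C8 epimers) | CC1C[C@@]2(C)CCCC(C)(C)C2=CC1=O
F4 | step 4 | 11-nor-5α-driman-7-one (trans-fused, C8 epimers) | CC1C[C@@]2(C)CCCC(C)(C)[C@@H]2CC1=O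
F5 | step 4 | 7-trimethylsilyloxy-11-nor-5α-drim-7-ene | C[Si](C)(C)OC1=C(C)C[C@@]2(C)CCCC(C)(C)[C@@H]2C1
F6 | step 4 | 11-nordrim-8-en-7-one | CC1=C[C@@]2(C)CCCC(C)(C)[C@@H]2CC1=O
F7 | step 4 | methyl 7-oxo-5α-drimane-11-carboxylate (C9–CH2–CO2Me; C8 and C9 epimers) | CC1C(CC(=O)OC)[C@@]2(C)CCCC(C)(C)[C@@H]2CC1=O
F8 | step 4 | 7-oxo-5α-drimane-11-carboxylic acid (C9–CH2–CO2H; C8 and C9 epimers) | CC1C(CC(=O)O)[C@@]2(C)CCCC(C)(C)[C@@H]2CC1=O
F9 | step 8 | 7,7:7',7'-bis(ethane-1,2-diyldisulfanediyl)-11,11'-bi(drim-8-ene), the bis(1,3-dithiolane) of 13 | CC1=C(CCC2=C(C)C4(SCCS4)C[C@H]5C(C)(C)CCC[C@]25C)[C@@]2(C)CCCC(C)(C)[C@@H]2CC13SCCS3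
F10 | step 7 | 8,8'-dibromo-11,11'-bi(5α-driman-7-one) (C8 and C9 epimers) | CC1(Br)C(CCC2C(C)(Br)C(=O)C[C@H]3C(C)(C)CCC[C@]23C)[C@@]2(C)CCCC(C)(C)[C@@H]2CC1=O
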